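**Plan**
1. Atom labels are those of the benzofuranone target 22 (O1, C2, C3, C3a, C4, C5, C6, C7, C7a); ring A is the cyclohexenone (C3a-C4-C5-C6-C7-C7a), ring B the tetrahydrofuran (O1-C2-C3-C3a-C7a).
2. Retrosynthesis: C6=O back to the C6 carbinol, then cut C6-C7 (ring A), then C7a=C7 (methylenation of a lactone carbonyl), then C3a-C4 and C3a-allyl (two enolate alkylations), then C2-C3 (crotylboration).
3. Enabling feature: in the vinylogous ester O1-C7a=C7-C6=O, C7 is the β-carbon of an enol ether built on the ring oxygen O1, and C6 is a carbonyl carbon held five atoms away through the quaternary C3a. An exocyclic enol ether C7a=C7H2 on ring B is therefore a neutral carbon nucleophile placed for six-ring closure onto a C6 aldehyde.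
4. Forward order: ring B first as a γ-lactone (its carbonyl carbon becomes C7a), quaternary C3a by two alkylations, lactone C=O to C=CH2, ring A last by C6-C7 closure and oxidation at C6.
5. Stereochemistry: C2/C3 from a catalytic asymmetric (Z)-crotylboration; C3a from the second alkylation, anti to the cis methyl/aryl pair; C5 from (S)-3-(benzyloxy)propane-1,2-diol, never enolised afterwards.

Key step: step 13

Remark: the Re-face selectivity of (R)-TRIP in the crotylboration of 1 is assumed by analogy with allylborations of aryl aldehydes under this catalyst; if the sense were the opposite, the (S) catalyst would be used.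

**Route**

Step 1
Reactants: 1 3,4,5-trimethoxybenzaldehyde; 2 (Z)-crotylboronic acid pinacol ester
Product: 3 (1R,2S)-2-methyl-1-(3,4,5-trimethoxyphenyl)but-3-en-1-ol
Conditions: (R)-3,3'-bis(2,4,6-triisopropylphenyl)-1,1'-binaphthyl-2,2'-diyl hydrogen phosphate [(R)-TRIP] (5 mol %), 4 Å molecular sieves, toluene, −30 °C; aqueous work-up
Reagents that add atoms: none
Why: Chiral phosphoric acid-catalysed crotylboration through a closed chair transition state, in which the (Z)-boronate should give the syn C2/C3 pair and the catalyst should select the Re face of the aldehyde (1R).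

Step 2
Reactants: 3 (1R,2S)-2-methyl-1-(3,4,5-trimethoxyphenyl)but-3-en-1-ol
Product: 5 (1R,2S)-2-methyl-1-(3,4,5-trimethoxyphenyl)butane-1,4-diol, via bis-borane adduct 4 (not isolated)
Conditions: 9-BBN (9-borabicyclo[3.3.1]nonane, 2.2 equiv), THF, 0 °C to rt; then NaOH, H2O2, 0 °C
Reagents that add atoms: hydrogen peroxide, OO
Why: Anti-Markovnikov hydroboration-oxidation of the terminal alkene (the first equivalent of borane is taken up by the hydroxyl group), which touches no stereocentre.

Step 3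
Reactants: 5 (1R,2S)-2-methyl-1-(3,4,5-trimethoxyphenyl)butane-1,4-diol
Product: 7 (4S,5R)-4-methyl-5-(3,4,5-trimethoxyphenyl)oxolan-2-one, via lactol 6 (not isolated)
Conditions: TEMPO ((2,2,6,6-tetramethylpiperidin-1-yl)oxyl, 0.2 equiv), PhI(OAc)2 (2.5 equiv), CH2Cl2, rt
Reagents that add atoms: none
Why: Oxidative lactonisation of a 1,4-diol, in which the primary alcohol is oxidised first, the hydroxy aldehyde closes to lactol 6 and this is oxidised to the γ-lactone with the cis aryl/methyl relationship retained.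

Step 4
Reactants: 7 (4S,5R)-4-methyl-5-(3,4,5-trimethoxyphenyl)oxolan-2-one; 8 allyl bromide
Product: 10 (3S,4S,5R)-3-allyl-4-methyl-5-(3,4,5-trimethoxyphenyl)oxolan-2-one, via lithium enolate 9 (not isolated)
Conditions: LDA (1.05 equiv), THF, −78 °C; then 8, −78 to −40 °C
Reagents that add atoms: none
Why: Lactone enolate alkylation, in which the allyl group should enter trans to the neighbouring methyl group; this centre is made planar again in step 9, so its configuration is not critical.

Step 5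
Reactants: 11 (S)-3-(benzyloxy)propane-1,2-diol
Product: 12 (R)-1-(benzyloxy)-3-[(tert-butyldiphenylsilyl)oxy]propan-2-ol
Conditions: TBDPSCl, imidazole, CH2Cl2, 0 °C
Reagents that add atoms: tert-butyl(chloro)diphenylsilane, CC(C)(C)[Si](Cl)(c1ccccc1)c1ccccc1
Why: Selective silylation of the primary hydroxyl group by the bulky silyl chloride.

Step 6
Reactants: 12 (R)-1-(benzyloxy)-3-[(tert-butyldiphenylsilyl)oxy]propan-2-ol
Product: 13 (R)-[3-(benzyloxy)-2-methoxypropoxy](tert-butyl)diphenylsilane
Conditions: Me3O·BF4, 1,8-bis(dimethylamino)naphthalene, CH2Cl2, rt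
Reagents that add atoms: trimethyloxonium tetrafluoroborate, C[O+](C)C.F[B-](F)(F)F
Why: O-Methylation with a Meerwein salt under non-basic conditions, which should avoid the 1,2-silyl migration that an alkoxide would allow.

Step 7
Reactants: 13 (R)-[3-(benzyloxy)-2-methoxypropoxy](tert-butyl)diphenylsilane
Product: 14 (R)-3-[(tert-butyldiphenylsilyl)oxy]-2-methoxypropan-1-ol
Conditions: H2 (1 atm), Pd/C, EtOAc, rt
Reagents that add atoms: none
Why: Hydrogenolysis of the benzyl ether, carried out before any alkene is present; silyl and methyl ethers are stable.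

Step 8
Reactants: 14 (R)-3-[(tert-butyldiphenylsilyl)oxy]-2-methoxypropan-1-ol
Product: 15 (S)-3-[(tert-butyldiphenylsilyl)oxy]-2-methoxypropyl trifluoromethanesulfonate
Conditions: Tf2O, 2,6-lutidine, CH2Cl2, −78 °C; used at once
Reagents that add atoms: trifluoromethanesulfonic anhydride, O=S(=O)(OS(=O)(=O)C(F)(F)F)C(F)(F)F
Why: Triflation of the primary alcohol to give an electrophile reactive enough for quaternary-centre formation; the stereocentre is not involved (the descriptor changes only by priority).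

Step 9
Reactants: 10 (3S,4S,5R)-3-allyl-4-methyl-5-(3,4,5-trimethoxyphenyl)oxolan-2-one; 15 (S)-3-[(tert-butyldiphenylsilyl)oxy]-2-methoxypropyl trifluoromethanesulfonate
Product: 17 (3S,4S,5R)-3-allyl-3-{(2R)-3-[(tert-butyldiphenylsilyl)oxy]-2-methoxypropyl}-4-methyl-5-(3,4,5-trimethoxyphenyl)oxolan-2-one, via lithium enolate 16 (not isolated)
Conditions: LiHMDS, THF-DMPU, −78 °C; then 15, −78 to −30 °C
Reagents that add atoms: none
Why: SN2 alkylation of the fully substituted lactone enolate by a primary triflate, in which the electrophile should approach anti to the cis C3 methyl and C2 aryl groups, so that C4 ends trans and the allyl group cis to the methyl group (C3a set as S) while C5 comes unchanged from 15.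

Step 10
Reactants: 17 (3S,4S,5R)-3-allyl-3-{(2R)-3-[(tert-butyldiphenylsilyl)oxy]-2-methoxypropyl}-4-methyl-5-(3,4,5-trimethoxyphenyl)oxolan-2-one
Product: 18 tert-butyl{(2R)-3-[(3S,4S,5R)-3-allyl-4-methyl-2-methylidene-5-(3,4,5-trimethoxyphenyl)oxolan-3-yl]-2-methoxypropoxy}diphenylsilane
Conditions: Cp2TiMe2 (3 equiv), toluene, 70 °C, dark; chromatography on Et3N-treated silica
Reagents that add atoms: bis(cyclopentadienyl)dimethyltitanium (Cp2TiMe2), C[Ti](C)(C1C=CC=C1)C1C=CC=C1
Why: Petasis methylenation, in which Cp2Ti=CH2 formed on heating adds to the lactone carbonyl and cycloreverts to the exocyclic enol ether; the quaternary C3a rules out migration of the double bond into ring B.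

Step 11
Reactants: 18 tert-butyl{(2R)-3-[(3S,4S,5R)-3-allyl-4-methyl-2-methylidene-5-(3,4,5-trimethoxyphenyl)oxolan-3-yl]-2-methoxypropoxy}diphenylsilane
Product: 19 (2R)-3-[(3S,4S,5R)-3-allyl-4-methyl-2-methylidene-5-(3,4,5-trimethoxyphenyl)oxolan-3-yl]-2-methoxypropan-1-ol
Conditions: Bu4NF, THF, 0 °C; basic work-up, crude product used
Reagents that add atoms: none
Why: Fluoride-induced desilylation in a basic medium, which should keep the acid-labile enol ether (and its possible ketalisation by the new hydroxyl group) under control.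

Step 12
Reactants: 19 (2R)-3-[(3S,4S,5R)-3-allyl-4-methyl-2-methylidene-5-(3,4,5-trimethoxyphenyl)oxolan-3-yl]-2-methoxypropan-1-ol
Product: 20 (2R)-3-[(3S,4S,5R)-3-allyl-4-methyl-2-methylidene-5-(3,4,5-trimethoxyphenyl)oxolan-3-yl]-2-methoxypropanal
Conditions: Dess-Martin periodinane, pyridine, CH2Cl2, 0 °C; used at once
Reagents that add atoms: none
Why: Dess-Martin oxidation buffered with pyridine, mild enough that the α-methoxy aldehyde should not enolise and the enol ether should survive.

Step 13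
Reactants: 20 (2R)-3-[(3S,4S,5R)-3-allyl-4-methyl-2-methylidene-5-(3,4,5-trimethoxyphenyl)oxolan-3-yl]-2-methoxypropanal
Product: 21 (2R,3S,3aS,5R)-3a-allyl-5-methoxy-3-methyl-2-(3,4,5-trimethoxyphenyl)-2,3,3a,4,5,6-hexahydro-1-benzofuran-6-ol (C6 epimers)
Conditions: MgBr2·OEt2 (2 equiv), 2,6-di-tert-butyl-4-methylpyridine (1.5 equiv), CH2Cl2, −78 to −20 °C; Et3N, then aqueous NaHCO3; crude product used
Reagents that add atoms: none
Why: MgBr2 should chelate the aldehyde oxygen and the C5 methoxy group and so activate C6; the terminal carbon C7 of the exocyclic enol ether attacks C6 to give a C7a oxocarbenium ion stabilised by O1, which loses a C7 proton to the hindered pyridine and so restores the enol ether as the ring A double bond C7=C7a. The closest known reaction type is the Lewis acid-promoted Prins (Mukaiyama aldol-type) addition of an alkyl enol ether to an aldehyde. Ring A closes in a 6-(enolendo)-exo-trig mode. The only new stereocentre is the C6 carbinol, which is not controlled and need not be, because step 14 turns it into the carbonyl carbon. The step needs chemoselectivity for the enol ether over the allyl group and the arene, secured by the far higher nucleophilicity of the enol ether, and regioselectivity for C7, which is the only nucleophilic carbon because C7a is fully substituted. C5 should stay intact because no enol or enolate of the aldehyde is formed under these non-basic, chelating, low-temperature conditions.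

Step 14
Reactants: 21 (2R,3S,3aS,5R)-3a-allyl-5-methoxy-3-methyl-2-(3,4,5-trimethoxyphenyl)-2,3,3a,4,5,6-hexahydro-1-benzofuran-6-ol
Product: 22 (2R,3S,3aS,5R)-3a-allyl-5-methoxy-3-methyl-2-(3,4,5-trimethoxyphenyl)-3,3a,4,5-tetrahydro-1-benzofuran-6(2H)-one
Conditions: MnO2 (activated, excess), CH2Cl2, rt
Reagents that add atoms: none
Why: MnO2 oxidation of the 3-alkoxyallylic alcohol to the vinylogous ester under neutral conditions, which should leave the C5-H next to the new carbonyl group and the terminal alkene untouched.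

**Compound list**
1 | 3,4,5-trimethoxybenzaldehyde | O=Cc1cc(OC)c(OC)c(OC)c1 | starting material
2 | (Z)-crotylboronic acid pinacol ester, 2-[(2Z)-but-2-en-1-yl]-4,4,5,5-tetramethyl-1,3,2-dioxaborolane | C/C=C\CB1OC(C)(C)C(C)(C)O1 | starting material
3 | (1R,2S)-2-methyl-1-(3,4,5-trimethoxyphenyl)but-3-en-1-ol | C=C[C@H](C)[C@@H](O)c1cc(OC)c(OC)c(OC)c1 | intermediate
4 | bis-borane adduct, 9-{(3S,4R)-4-[(9-borabicyclo[3.3.1]nonan-9-yl)oxy]-3-methyl-4-(3,4,5-trimethoxyphenyl)butyl}-9-borabicyclo[3.3.1]nonane | C(C[C@H](C)[C@@H](OB1C2CCCC1CCC2)c1cc(OC)c(OC)c(OC)c1)B1C2CCCC1CCC2 | intermediate (not isolated)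
5 | (1R,2S)-2-methyl-1-(3,4,5-trimethoxyphenyl)butane-1,4-diol | OCC[C@H](C)[C@@H](O)c1cc(OC)c(OC)c(OC)c1 | intermediate
6 | lactol, (4S,5R)-4-methyl-5-(3,4,5-trimethoxyphenyl)oxolan-2-ol (both anomers) | OC1C[C@H](C)[C@H](c2cc(OC)c(OC)c(OC)c2)O1 | intermediate (not isolated)
7 | (4S,5R)-4-methyl-5-(3,4,5-trimethoxyphenyl)oxolan-2-one | O=C1C[C@H](C)[C@H](c2cc(OC)c(OC)c(OC)c2)O1 | intermediate
8 | allyl bromide | C=CCBr | starting material
9 | lithium enolate of 7 | [Li+].[O-]C1=C[C@H](C)[C@H](c2cc(OC)c(OC)c(OC)c2)O1 | intermediate (not isolated)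
10 | (3S,4S,5R)-3-allyl-4-methyl-5-(3,4,5-trimethoxyphenyl)oxolan-2-one | O=C1[C@@H](CC=C)[C@H](C)[C@H](c2cc(OC)c(OC)c(OC)c2)O1 | intermediate
11 | (S)-3-(benzyloxy)propane-1,2-diol | OC[C@H](O)COCc1ccccc1 | starting material
12 | (R)-1-(benzyloxy)-3-[(tert-butyldiphenylsilyl)oxy]propan-2-ol | CC(C)(C)[Si](c1ccccc1)(c1ccccc1)OC[C@H](O)COCc1ccccc1 | intermediate
13 | (R)-[3-(benzyloxy)-2-methoxypropoxy](tert-butyl)diphenylsilane | CC(C)(C)[Si](c1ccccc1)(c1ccccc1)OC[C@H](OC)COCc1ccccc1 | intermediate
14 | (R)-3-[(tert-butyldiphenylsilyl)oxy]-2-methoxypropan-1-ol | CC(C)(C)[Si](c1ccccc1)(c1ccccc1)OC[C@H](OC)CO | intermediate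
15 | (S)-3-[(tert-butyldiphenylsilyl)oxy]-2-methoxypropyl trifluoromethanesulfonate | CC(C)(C)[Si](c1ccccc1)(c1ccccc1)OC[C@H](OC)COS(=O)(=O)C(F)(F)F | intermediate
16 | lithium enolate of 10 | [Li+].[O-]C1=C(CC=C)[C@H](C)[C@H](c2cc(OC)c(OC)c(OC)c2)O1 | intermediate (not isolated)
17 | (3S,4S,5R)-3-allyl-3-{(2R)-3-[(tert-butyldiphenylsilyl)oxy]-2-methoxypropyl}-4-methyl-5-(3,4,5-trimethoxyphenyl)oxolan-2-one | O=C1[C@@](CC=C)(C[C@@H](OC)CO[Si](c2ccccc2)(c2ccccc2)C(C)(C)C)[C@H](C)[C@H](c2cc(OC)c(OC)c(OC)c2)O1 | intermediate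
18 | tert-butyl{(2R)-3-[(3S,4S,5R)-3-allyl-4-methyl-2-methylidene-5-(3,4,5-trimethoxyphenyl)oxolan-3-yl]-2-methoxypropoxy}diphenylsilane | C=C1O[C@@H](c2cc(OC)c(OC)c(OC)c2)[C@@H](C)[C@]1(CC=C)C[C@@H](OC)CO[Si](c2ccccc2)(c2ccccc2)C(C)(C)C | intermediate
19 | (2R)-3-[(3S,4S,5R)-3-allyl-4-methyl-2-methylidene-5-(3,4,5-trimethoxyphenyl)oxolan-3-yl]-2-methoxypropan-1-ol | C=C1O[C@@H](c2cc(OC)c(OC)c(OC)c2)[C@@H](C)[C@]1(CC=C)C[C@@H](OC)CO | intermediate
20 | (2R)-3-[(3S,4S,5R)-3-allyl-4-methyl-2-methylidene-5-(3,4,5-trimethoxyphenyl)oxolan-3-yl]-2-methoxypropanal | C=C1O[C@@H](c2cc(OC)c(OC)c(OC)c2)[C@@H](C)[C@]1(CC=C)C[C@@H](OC)C=O | intermediate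
21 | (2R,3S,3aS,5R)-3a-allyl-5-methoxy-3-methyl-2-(3,4,5-trimethoxyphenyl)-2,3,3a,4,5,6-hexahydro-1-benzofuran-6-ol (C6 epimers) | C=CC[C@@]12C[C@@H](OC)C(O)C=C1O[C@@H](c1cc(OC)c(OC)c(OC)c1)[C@H]2C | intermediate
22 | (2R,3S,3aS,5R)-3a-allyl-5-methoxy-3-methyl-2-(3,4,5-trimethoxyphenyl)-3,3a,4,5-tetrahydro-1-benzofuran-6(2H)-one | C=CC[C@@]12C[C@@H](OC)C(=O)C=C1O[C@@H](c1cc(OC)c(OC)c(OC)c1)[C@H]2C | target

**Step count and risks**
Total steps: 14. Longest linear sequence: 10 steps (steps 1-4 and 9-14; the branch 5-8 followed by 9-14 is equally long).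

Steps most likely to fail:

Step 13. Hydration or oligomerisation of the exocyclic enol ether, or ionisation of the 3-alkoxyallylic alcohol that is formed, may outrun clean ring closure. The fallback sets out from 17 and comes back at 21; it closes C6-C7 with a vinylchromium nucleophile instead of a cationic enol ether addition. Lactone 17 is reduced with i-Bu2AlH (CH2Cl2, −78 °C) to the lactol F1. The Ohira-Bestmann reagent (K2CO3, MeOH) converts this into the alkynol F2, which carries a free C2 hydroxyl group and a terminal alkyne on C3a. Iodoetherification (I2, NaHCO3, MeCN, 0 °C; 5-exo-dig anti addition) should give the (E)-iodomethylidene tetrahydrofuran F3, with iodine trans to O1 and therefore cis to C3a. Bu4NF then gives the primary alcohol F4 and buffered Dess-Martin oxidation the aldehyde F5. A Nozaki-Hiyama-Kishi cyclisation (CrCl2, catalytic NiCl2, DMF, rt) closes ring A to 21.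

Step 9. The SN2 displacement at the β-branched, β-oxygenated triflate may be slow, so that O-alkylation, elimination or decay of the triflate competes with formation of the quaternary centre. The fallback sets out from 10 and comes back at 17; it replaces the alkylation by a conjugate addition. Enolate 16 is added to methyl 2-methoxyacrylate (THF, −78 °C), from the same face, to give the methyl ester F6 as a mixture at C5. NaBH4 in MeOH should reduce the activated α-methoxy ester in the presence of the hindered lactone to the primary alcohol F7. Silylation (TBDPSCl, imidazole) gives 17 together with its C5 epimer, which is removed by chromatography.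

Step 10. Methylenation of the neopentyl-type lactone carbonyl may be sluggish, with thermal decay of the titanium reagent taking over. The fallback sets out from 17 and comes back at 18; it adds the carbon as a nucleophile and then eliminates. MeLi (1.1 equiv, THF, −78 °C) adds once to the lactone to give the hemiketal F8. MsCl and Et3N (CH2Cl2, 0 °C) eliminate through the C7a oxocarbenium ion, whose only β-hydrogens are on the methyl group, to give 18.

**Further compounds**
F1 | step 13 | (3S,4S,5R)-3-allyl-3-{(2R)-3-[(tert-butyldiphenylsilyl)oxy]-2-methoxypropyl}-4-methyl-5-(3,4,5-trimethoxyphenyl)oxolan-2-ol (lactol, both anomers) | OC1O[C@@H](c2cc(OC)c(OC)c(OC)c2)[C@@H](C)[C@]1(CC=C)C[C@@H](OC)CO[Si](c2ccccc2)(c2ccccc2)C(C)(C)C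
F2 | step 13 | (1R,2S,3S)-3-{(2R)-3-[(tert-butyldiphenylsilyl)oxy]-2-methoxypropyl}-3-ethynyl-2-methyl-1-(3,4,5-trimethoxyphenyl)hex-5-en-1-ol | C#C[C@@](CC=C)(C[C@@H](OC)CO[Si](c1ccccc1)(c1ccccc1)C(C)(C)C)[C@H](C)[C@@H](O)c1cc(OC)c(OC)c(OC)c1
F3 | step 13 | tert-butyl{(2R)-3-[(2E,3S,4S,5R)-3-allyl-2-(iodomethylidene)-4-methyl-5-(3,4,5-trimethoxyphenyl)oxolan-3-yl]-2-methoxypropoxy}diphenylsilane | I/C=C1/O[C@@H](c2cc(OC)c(OC)c(OC)c2)[C@@H](C)[C@]1(CC=C)C[C@@H](OC)CO[Si](c2ccccc2)(c2ccccc2)C(C)(C)C
F4 | step 13 | (2R)-3-[(2E,3S,4S,5R)-3-allyl-2-(iodomethylidene)-4-methyl-5-(3,4,5-trimethoxyphenyl)oxolan-3-yl]-2-methoxypropan-1-ol | I/C=C1/O[C@@H](c2cc(OC)c(OC)c(OC)c2)[C@@H](C)[C@]1(CC=C)C[C@@H](OC)CO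
F5 | step 13 | (2R)-3-[(2E,3S,4S,5R)-3-allyl-2-(iodomethylidene)-4-methyl-5-(3,4,5-trimethoxyphenyl)oxolan-3-yl]-2-methoxypropanal | I/C=C1/O[C@@H](c2cc(OC)c(OC)c(OC)c2)[C@@H](C)[C@]1(CC=C)C[C@@H](OC)C=O
F6 | step 9 | methyl 3-[(3S,4S,5R)-3-allyl-4-methyl-2-oxo-5-(3,4,5-trimethoxyphenyl)oxolan-3-yl]-2-methoxypropanoate (epimers at the methoxy carbon) | O=C1[C@@](CC=C)(CC(OC)C(=O)OC)[C@H](C)[C@H](c2cc(OC)c(OC)c(OC)c2)O1
F7 | step 9 | (3S,4S,5R)-3-allyl-3-(3-hydroxy-2-methoxypropyl)-4-methyl-5-(3,4,5-trimethoxyphenyl)oxolan-2-one (epimers at the methoxy carbon) | O=C1[C@@](CC=C)(CC(OC)CO)[C@H](C)[C@H](c2cc(OC)c(OC)c(OC)c2)O1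
F8 | step 10 | (3S,4S,5R)-3-allyl-3-{(2R)-3-[(tert-butyldiphenylsilyl)oxy]-2-methoxypropyl}-2,4-dimethyl-5-(3,4,5-trimethoxyphenyl)oxolan-2-ol (hemiketal) | CC1(O)O[C@@H](c2cc(OC)c(OC)c(OC)c2)[C@@H](C)[C@]1(CC=C)C[C@@H](OC)CO[Si](c2ccccc2)(c2ccccc2)C(C)(C)C
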